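## Analysis of the target

- Target 25 is an open C1–C10 terpenoid chain joined through an exocyclic alkene to a γ-butyrolactone. The ring consists of C11, C12, C13, the ring oxygen and the carbonyl carbon C20, and C10=C11 is (E): C9 lies trans to the lactone carbonyl and cis to C12.
- Along the chain, C1 carries the benzoate, C2=C3 is (Z) as in nerol, C6=C7 is (E) and C8 carries an acetate. On the ring, C12 carries the second acetate and C13 the 2-methylprop-1-enyl group (C14=C15).
- There are three stereocentres. C12 (S) and C13 (R) are neighbours and trans on the ring, which is an anti 1,2-diol in the open chain. C8 (R) is separated from them by C9 and the C10=C11 alkene and cannot be relayed from the ring.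
- All four C–O bonds at C1, C8, C12 and C13 are allylic, so acid and low-valent late transition metals can ionise them. The C12 acetate on the alkylidene lactone is a Morita–Baylis–Hillman-acetate motif that nucleophiles can displace in the conjugate sense.
- One benzoate, two acetates and a lactone in one molecule rule out a late selective ester hydrolysis, so each acyl group has to arrive on the right oxygen.
- The difficulties are therefore the remote C8 stereocentre, the (E)-trisubstituted exocyclic alkene and the placement of the acyl groups.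
- The strategy rests on one feature: C9 is the γ-carbon of the C20 carbonyl through C10=C11, and C8 is a carbinol carbon next to the (E)-C6=C7(CH3) unit, i.e. the carbonyl carbon of an (E)-2-methyl enal that nerol (1) gives by allylic oxidation. C8–C9 is thus a vinylogous aldol bond.

## Retrosynthetic reasoning

**25 ⇒ 24.** The two acetates at C8 and C12 are removed first. Both oxygens receive the same acyl group, so one acetylation of diol lactone 24 finishes the synthesis. The C1 benzoate is placed on nerol at the very start, so the three ester types never have to be told apart.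

**24 ⇒ 22.** The lactone C20–O bond is opened to the methyl ester 22 with C12 and C13 as silyl ethers. In the forward sense, fluoride frees the C13 hydroxyl, which closes the five-membered ring on the ester. The C8 hydroxyl cannot reach C20 across the (E)-alkene, and the C12 hydroxyl would have to form a four-membered ring, so only the γ-lactone is expected.

**22 ⇒ 20 + 5.** The C8–C9 bond is cut. This is the one bond that divides the molecule into the terpenoid chain and the stereodefined ring half, lies next to the isolated stereocentre, and has natural polarity: γ-nucleophilic silyl dienolate 20 and electrophilic enal 5. The cut gives convergence and lets one step form the bond, the C8 carbinol and the conjugated (E)-C10=C11 alkene. The forward reaction must attack through C9 and not C11, add to one face of the aldehyde, and return the ester with C9 trans to C20.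

**5 ⇒ 4 ⇒ 3 ⇒ 1 + 2.** The enal oxygen at C8 is traced to the (E)-methyl group of the terminal alkene of neryl benzoate 3, made from 1 and 2. Allylic oxidation at that methyl fixes the (E)-C6=C7 geometry. The benzoate deactivates the C2=C3 alkene, so the oxidation goes to the far end.

**20 ⇒ 18 ⇒ 17 ⇒ 14 + 15.** The dienolate comes from 2-ethylidene ester 18 by γ-deprotonation and O-silylation, and 18 from alcohol 17 by silylation. In 17 the C11–C12 bond is cut to the α-silyloxy aldehyde 14 and bromo enoate 15. A chromium-mediated alkenylation under Felkin–Anh control should set C12 anti to C13. The ethylidene geometry is erased when the dienolate forms, so no geometric purity is needed there.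

**14 ⇒ 13 ⇒ 12 ⇒ 11 ⇒ 10 ⇒ 7 + 8 ⇒ 6.** C13 is taken from the chiral pool. In (R)-solketal 6 the free hydroxymethyl carbon becomes the alkene carbon C14 (oxidation to 7, Wittig reaction with the ylide from 8). The ring CH2O carbon becomes the aldehyde carbon C12 (acetal cleavage to 11, bis-silylation to 12, primary desilylation to 13, oxidation to 14). Swapping the roles of the two carbons is what turns the (R)-configured starting material into the (13R) centre.

## Alternatives that were turned down

**Alternative 1:** palladium cyclocarbonylation of an alkynyl diol.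
- Disconnection: the lactone bonds C20–O and C11–C20 are cut, with C20 coming from CO, which leads back to alkynyl diol A2 with a C10≡C11 triple bond.
- Forward key step: under CO with PdCl2(PPh3)2 and SnCl2, the C13 hydroxyl of A2 forms an alkoxycarbonyl-palladium unit that adds syn across the alkyne; protonolysis gives hydroxy lactone A1.
- For it: ring, carbonyl and (E)-alkene arise in one step whose geometry is fixed by the syn addition. A2 is reachable by acetylide addition to aldehyde 14.
- Against it:
  - A slim acetylide usually adds to an α-silyloxy aldehyde with poor Felkin–Anh selectivity, so C12 is less secure than with a bulky alkenylchromium reagent.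
  - The free propargylic C12 hydroxyl can carbonylate to a four-membered alkylidene lactone or ionise under SnCl2.
  - Zerovalent palladium would ionise an allylic C1 benzoate, so C1 has to be a silyl ether as in A1. The endgame then needs C12 acetylation, double desilylation, selective primary benzoylation and C8 acetylation: four steps instead of two.
  - C8 still needs its own asymmetric step in the alkyne fragment.
- Comparison: alternative 1 is stronger on alkene geometry (mechanism instead of a conformational preference) and needs no chiral catalyst at the fragment union. The chosen strategy offers instead the C8 centre and the union in one step, the native benzoate throughout, and a two-step endgame.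

**Alternative 2:** electrochemical decarboxylative alkenylation at C9–C10.
- Disconnection: the sp3–sp2 bond C9–C10 is cut to the N-hydroxyphthalimide ester A4 (carrying C8) and the (E)-iodomethylene lactone A5. A5 derives from 2-deoxy-D-ribono-1,4-lactone A6, which already has the (12S,13R)-trans arrangement.
- Forward key step: at a cathode with NiCl2·glyme and 2,2'-bipyridine, A4 loses CO2 to give the primary C9 radical, which is captured by the alkenylnickel species from A5 to give tris-silyl ether A3.
- For it: both ring stereocentres come from A6 without any diastereoselective step. The radical coupling tolerates esters and silyl ethers, and the alkene geometry is carried in by A5.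
- Against it:
  - A5 is long: protection, replacement of C5 of A6 by the isobutenyl group through an epimerisable α-alkoxy aldehyde, and a stereodefined iodomethylenation at C11.
  - A4 needs C8 from a separate asymmetric acetate aldol on enal 5, then protection, hydrolysis and activation.
  - The β-silyloxy alkylnickel intermediate can lose silyloxide.
  - The C9 radical can add directly to C10 of the acceptor A5 and expel iodine, which does not guarantee the (E)-geometry.
  - Three silyl ethers must be exchanged for one benzoate and two acetates (about three steps).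
- Comparison: alternative 2 is stronger on the security of C12 and C13. The chosen strategy sets C12 by a Felkin–Anh-controlled addition early, on small fragments where a minor isomer is removed cheaply, and is much shorter.

**Alternative 3:** late chromium alkenylation at C11–C12.
- Disconnection: C11–C12 is cut to the (Z)-2-iodoenoate A8, which holds C1–C11 and C20 with the C8 silyl ether, and the (R)-2-(triethylsilyloxy) aldehyde A9.
- Forward key step: CrCl2 with catalytic NiCl2 turns A8 into an alkenylchromium reagent that adds to A9 anti to the silyloxy group, giving hydroxy ester A7.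
- For it: it is the most convergent plan, runs under neutral conditions, uses the same Felkin–Anh control as step 10 of the chosen route, and needs no strong base and no silyl dienolate.
- Against it:
  - A8 needs C8 set first (acetate aldol on 5), then protection, chain extension to the aldehyde and a (Z)-selective iodo-olefination, roughly six steps with their own geometry problem.
  - The diastereoselective step comes last, on the most valuable material, and a wrong C12 epimer cannot be recycled.
  - The allylic benzoate is exposed to zerovalent nickel.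
- Comparison: alternative 3 is stronger in that it does not depend on a crowded dienolate reacting at its γ-carbon. The chosen strategy runs the chromium step early with the simple bromide 15 and gains C8 catalytically in the union step.

Key step: step 13

Remarks and assumptions:
- The carbon numbering C1–C20 of the target is used for all intermediates. TBS = tert-butyldimethylsilyl.
- The catalyst of step 13, called "(R,R)-bisphosphoramide" below, consists of two cyclic phosphoramide units made from (R)-N,N'-dimethyl-1,1'-binaphthyl-2,2'-diamine, joined through their exocyclic N-methyl nitrogen atoms by a pentane-1,5-diyl chain.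
- Assumption: the (R,R)-bisphosphoramide is taken to direct the nucleophile to the Re face of enal 5, which gives (8R). If a test reaction shows the opposite sense, the (S,S)-catalyst is used with no other change.

## Route

Step 1
Reactants: 1 nerol; 2 benzoyl chloride
Product: 3 neryl benzoate [(2Z)-3,7-dimethylocta-2,6-dien-1-yl benzoate]
Conditions: Et3N, DMAP (cat.), CH2Cl2, 0 °C → rt
Reagents that add atoms: none
Why: DMAP-catalysed acylation of a primary allylic alcohol by an acid chloride (nucleophilic acyl substitution); the (Z)-C2=C3 alkene is untouched, and the benzoate is the final C1 ester and deactivates the C2=C3 alkene for step 2.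

Step 2
Reactants: 3 neryl benzoate
Product: 4 (2Z,6E)-8-hydroxy-3,7-dimethylocta-2,6-dien-1-yl benzoate
Conditions: SeO2 (cat.), t-BuOOH, salicylic acid (cat.), CH2Cl2, rt
Reagents that add atoms: tert-butyl hydroperoxide, CC(C)(C)OO (source of the new oxygen, passed on by the SeO2 catalyst, O=[Se]=O)
Why: Riley allylic oxidation (ene reaction, then [2,3]-sigmatropic shift): the electron-rich terminal alkene reacts in preference to the ester-deactivated C2=C3 alkene and the (E)-methyl group is oxidised, which fixes the (E)-C6=C7 geometry; any enal 5 formed by over-oxidation is carried into step 3 together with 4.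

Step 3
Reactants: 4 (2Z,6E)-8-hydroxy-3,7-dimethylocta-2,6-dien-1-yl benzoate
Product: 5 (2Z,6E)-3,7-dimethyl-8-oxoocta-2,6-dien-1-yl benzoate
Conditions: MnO2 (activated, excess), CH2Cl2, rt
Reagents that add atoms: none
Why: Heterogeneous MnO2 oxidation is selective for allylic alcohols and stops at the enal; the benzoate and both alkene geometries are not affected.

Step 4
Reactants: 6 (R)-solketal [(4R)-(2,2-dimethyl-1,3-dioxolan-4-yl)methanol]
Product: 7 (4S)-2,2-dimethyl-1,3-dioxolane-4-carbaldehyde
Conditions: (COCl)2, DMSO, CH2Cl2, −78 °C; Et3N, −78 °C → 0 °C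
Reagents that add atoms: none
Why: Swern oxidation at low temperature leaves the α-stereocentre intact (the descriptor changes from R to S only through the ranking of the groups); non-aqueous work-up and immediate use avoid hydration and oligomerisation of the aldehyde.

Step 5
Reactants: 7 (4S)-2,2-dimethyl-1,3-dioxolane-4-carbaldehyde; 8 isopropyltriphenylphosphonium iodide
Product: 10 (4R)-2,2-dimethyl-4-(2-methylprop-1-en-1-yl)-1,3-dioxolane, via isopropylidenetriphenylphosphorane 9 (not isolated)
Conditions: 8, n-BuLi, THF, 0 °C; then 7, −78 °C → rt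
Reagents that add atoms: none
Why: Wittig olefination with a non-stabilised ylide; the new alkene carbon carries two methyl groups, so there is no geometry to control, and addition at −78 °C keeps the α-stereocentre.

Step 6
Reactants: 10 (4R)-2,2-dimethyl-4-(2-methylprop-1-en-1-yl)-1,3-dioxolane
Product: 11 (2R)-4-methylpent-3-ene-1,2-diol
Conditions: AcOH/H2O (4:1), rt
Reagents that add atoms: none
Why: Acetal hydrolysis runs through the dialkoxycarbenium ion at the acetal carbon, which forms far more easily than an allylic cation at C13, so weak acid at room temperature should leave the allylic C–O bond and the stereocentre alone.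

Step 7
Reactants: 11 (2R)-4-methylpent-3-ene-1,2-diol
Product: 12 (2R)-1,2-bis(tert-butyldimethylsilyloxy)-4-methylpent-3-ene
Conditions: TBSCl, imidazole, DMF, rt
Reagents that add atoms: tert-butyldimethylsilyl chloride, CC(C)(C)[Si](C)(C)Cl
Why: Standard imidazole-mediated silylation of both hydroxyl groups; no stereocentre is involved.

Step 8
Reactants: 12 (2R)-1,2-bis(tert-butyldimethylsilyloxy)-4-methylpent-3-ene
Product: 13 (2R)-2-(tert-butyldimethylsilyloxy)-4-methylpent-3-en-1-ol
Conditions: HF·pyridine, pyridine, THF, 0 °C
Reagents that add atoms: none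
Why: Buffered fluoride cleaves the unhindered primary silyl ether much faster than the secondary one; diol 11 from over-cleavage can be returned to step 7.

Step 9
Reactants: 13 (2R)-2-(tert-butyldimethylsilyloxy)-4-methylpent-3-en-1-ol
Product: 14 (2R)-2-(tert-butyldimethylsilyloxy)-4-methylpent-3-enal
Conditions: Dess–Martin periodinane, NaHCO3, CH2Cl2, 0 °C → rt
Reagents that add atoms: none
Why: Dess–Martin oxidation under buffered, neutral conditions; the α-hydrogen of 14 is allylic and α to the carbonyl, so the aldehyde is not chromatographed and is used at once to avoid epimerisation or alkene migration.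

Step 10
Reactants: 14 (2R)-2-(tert-butyldimethylsilyloxy)-4-methylpent-3-enal; 15 methyl (2Z)-2-bromobut-2-enoate
Product: 17 methyl (2E)-2-[(1S,2R)-2-(tert-butyldimethylsilyloxy)-1-hydroxy-4-methylpent-3-en-1-yl]but-2-enoate, via alkenylchromium dichloride 16 (not isolated)
Conditions: CrCl2 (excess), NiCl2 (cat.), DMF, rt
Reagents that add atoms: none
Why: Nozaki–Hiyama–Kishi reaction: zerovalent nickel formed in the flask inserts into the C–Br bond, transmetalation to trivalent chromium gives 16, and this adds to the aldehyde alone under neutral conditions that do not enolise 14. The new C12 centre is set by the polar Felkin–Anh model (attack anti to the C13–OSi bond), giving the 12,13-anti, (12S) isomer; the ethylidene geometry does not matter because step 12 erases it.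

Step 11
Reactants: 17 methyl (2E)-2-[(1S,2R)-2-(tert-butyldimethylsilyloxy)-1-hydroxy-4-methylpent-3-en-1-yl]but-2-enoate
Product: 18 methyl (2E)-2-[(1S,2R)-1,2-bis(tert-butyldimethylsilyloxy)-4-methylpent-3-en-1-yl]but-2-enoate
Conditions: TBSOTf, 2,6-lutidine, CH2Cl2, −78 °C → 0 °C
Reagents that add atoms: tert-butyldimethylsilyl trifluoromethanesulfonate, CC(C)(C)[Si](C)(C)OS(=O)(=O)C(F)(F)F
Why: Silyl triflate with a hindered base silylates the crowded secondary allylic hydroxyl without ionising it; masking the hydroxyl is needed before the strong base of step 12.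

Step 12
Reactants: 18 methyl (2E)-2-[(1S,2R)-1,2-bis(tert-butyldimethylsilyloxy)-4-methylpent-3-en-1-yl]but-2-enoate
Product: 20 (4S,5R)-4,5-bis(tert-butyldimethylsilyloxy)-3-[(tert-butyldimethylsilyloxy)(methoxy)methylidene]-7-methylocta-1,6-diene, via lithium dienolate 19 (not isolated)
Conditions: LDA, DMPU, THF, −78 °C; TBSCl, −78 °C → 0 °C; non-aqueous work-up
Reagents that add atoms: tert-butyldimethylsilyl chloride, CC(C)(C)[Si](C)(C)Cl
Why: Vinylogous (γ) deprotonation of a 2-alkylidene ester by LDA in the presence of DMPU, then O-silylation of the dienolate; conjugate addition of the amide is blocked by the substituted β- and α-carbons, C12–H is not acidified by the carbonyl, and the C12 and C13 centres are not touched.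

Step 13
Reactants: 20 (4S,5R)-4,5-bis(tert-butyldimethylsilyloxy)-3-[(tert-butyldimethylsilyloxy)(methoxy)methylidene]-7-methylocta-1,6-diene; 5 (2Z,6E)-3,7-dimethyl-8-oxoocta-2,6-dien-1-yl benzoate
Product: 22 methyl (2E,5R,6E,10Z)-12-(benzoyloxy)-2-[(1S,2R)-1,2-bis(tert-butyldimethylsilyloxy)-4-methylpent-3-en-1-yl]-5-hydroxy-6,10-dimethyldodeca-2,6,10-trienoate, via trichlorosilyl ether 21 (not isolated)
Conditions: SiCl4, (R,R)-bisphosphoramide (5 mol %), i-Pr2NEt (cat.), CH2Cl2, −78 °C; then aq. NaHCO3/KF
Reagents that add atoms: none
Why: SiCl4 alone is too weak a Lewis acid; the bisphosphoramide ionises one chloride and forms a chiral trichlorosilyl cation that binds the carbonyl oxygen of enal 5 and shields one of its faces. Dienolate 20 attacks through an open transition state with its unhindered γ-carbon C9, since the α-carbon C11 carries the branched bis-silyloxy group and faces the bulky bound silicon unit. Chloride then removes the silyl group from the ester oxygen as TBSCl and the aldolate leaves the catalyst as trichlorosilyl ether 21, which the aqueous quench hydrolyses to 22. The closest known reaction type is the SiCl4/chiral bisphosphoramide vinylogous Mukaiyama aldol of α-methyl ester dienolates with conjugated aldehydes; only the size of the α-substituent is new. No ring is closed. The new C8 centre is controlled by the catalyst (Re-face attack, 8R); C12 and C13 are four and five bonds from the reacting carbon and are not expected to override it. The (E)-C10=C11 geometry follows from the s-trans conformation of the C9=C10–C11=C20 diene, because the s-cis form would push C9 against the ketene acetal oxygen substituents. The step needs γ-regioselectivity, (E)-geometry, 1,2-addition to the enal and facial selectivity, and at −78 °C with an amine buffer the benzoate and silyl ethers should be inert.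

Step 14
Reactants: 22 methyl (2E,5R,6E,10Z)-12-(benzoyloxy)-2-[(1S,2R)-1,2-bis(tert-butyldimethylsilyloxy)-4-methylpent-3-en-1-yl]-5-hydroxy-6,10-dimethyldodeca-2,6,10-trienoate
Product: 24 (2Z,6E,8R)-8-hydroxy-10-[(3E,4S,5R)-4-hydroxy-5-(2-methylprop-1-en-1-yl)-2-oxooxolan-3-ylidene]-3,7-dimethyldeca-2,6-dien-1-yl benzoate, via triol methyl ester 23 (not isolated)
Conditions: HF·pyridine, pyridine, THF, 0 °C → rt; then PPTS (cat.), CH2Cl2, rt
Reagents that add atoms: none
Why: Fluoride removes both secondary silyl ethers, and the freed C13 hydroxyl attacks the methyl ester to close the five-membered lactone (intramolecular transesterification); the C8 hydroxyl cannot reach C20 across the (E)-alkene and the C12 hydroxyl would give a four-membered ring, so only the γ-lactone forms, with C12 and C13 unchanged and trans.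

Step 15
Reactants: 24 (2Z,6E,8R)-8-hydroxy-10-[(3E,4S,5R)-4-hydroxy-5-(2-methylprop-1-en-1-yl)-2-oxooxolan-3-ylidene]-3,7-dimethyldeca-2,6-dien-1-yl benzoate
Product: 25 (2Z,6E,8R)-8-acetoxy-10-[(3E,4S,5R)-4-acetoxy-5-(2-methylprop-1-en-1-yl)-2-oxooxolan-3-ylidene]-3,7-dimethyldeca-2,6-dien-1-yl benzoate (target CNP0262857.1)
Conditions: Ac2O, pyridine, CH2Cl2, 0 °C → rt (no DMAP)
Reagents that add atoms: acetic anhydride, CC(=O)OC(C)=O
Why: Acetylation of both secondary hydroxyls with retention at C8 and C12; DMAP is left out because a strong nucleophilic catalyst could displace the new C12 acetate of the alkylidene lactone in the conjugate sense.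

## Compound list

1 | nerol, (2Z)-3,7-dimethylocta-2,6-dien-1-ol | CC(C)=CCC/C(C)=C\CO | starting material
2 | benzoyl chloride | O=C(Cl)c1ccccc1 | starting material
3 | neryl benzoate, (2Z)-3,7-dimethylocta-2,6-dien-1-yl benzoate | CC(C)=CCC/C(C)=C\COC(=O)c1ccccc1 | intermediate
4 | (2Z,6E)-8-hydroxy-3,7-dimethylocta-2,6-dien-1-yl benzoate | OC/C(C)=C/CC/C(C)=C\COC(=O)c1ccccc1 | intermediate
5 | (2Z,6E)-3,7-dimethyl-8-oxoocta-2,6-dien-1-yl benzoate | O=C/C(C)=C/CC/C(C)=C\COC(=O)c1ccccc1 | intermediate
6 | (R)-solketal, (4R)-(2,2-dimethyl-1,3-dioxolan-4-yl)methanol | OC[C@@H]1COC(C)(C)O1 | starting material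
7 | (4S)-2,2-dimethyl-1,3-dioxolane-4-carbaldehyde | O=C[C@@H]1COC(C)(C)O1 | intermediate
8 | isopropyltriphenylphosphonium iodide | CC(C)[P+](c1ccccc1)(c1ccccc1)c1ccccc1.[I-] | starting material
9 | isopropylidenetriphenylphosphorane | CC(C)=P(c1ccccc1)(c1ccccc1)c1ccccc1 | intermediate (not isolated)
10 | (4R)-2,2-dimethyl-4-(2-methylprop-1-en-1-yl)-1,3-dioxolane | CC(C)=C[C@@H]1COC(C)(C)O1 | intermediate
11 | (2R)-4-methylpent-3-ene-1,2-diol | CC(C)=C[C@@H](O)CO | intermediate
12 | (2R)-1,2-bis(tert-butyldimethylsilyloxy)-4-methylpent-3-ene | CC(C)=C[C@@H](O[Si](C)(C)C(C)(C)C)CO[Si](C)(C)C(C)(C)C | intermediate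
13 | (2R)-2-(tert-butyldimethylsilyloxy)-4-methylpent-3-en-1-ol | CC(C)=C[C@@H](O[Si](C)(C)C(C)(C)C)CO | intermediate
14 | (2R)-2-(tert-butyldimethylsilyloxy)-4-methylpent-3-enal | CC(C)=C[C@@H](O[Si](C)(C)C(C)(C)C)C=O | intermediate
15 | methyl (2Z)-2-bromobut-2-enoate | C/C=C(\Br)C(=O)OC | starting material
16 | methyl (2Z)-2-(dichlorochromio)but-2-enoate (alkenylchromium dichloride) | C/C=C(\[Cr](Cl)Cl)C(=O)OC | intermediate (not isolated)
17 | methyl (2E)-2-[(1S,2R)-2-(tert-butyldimethylsilyloxy)-1-hydroxy-4-methylpent-3-en-1-yl]but-2-enoate | COC(=O)/C(=C/C)[C@H](O)[C@H](O[Si](C)(C)C(C)(C)C)C=C(C)C | intermediate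
18 | methyl (2E)-2-[(1S,2R)-1,2-bis(tert-butyldimethylsilyloxy)-4-methylpent-3-en-1-yl]but-2-enoate | COC(=O)/C(=C/C)[C@H](O[Si](C)(C)C(C)(C)C)[C@H](O[Si](C)(C)C(C)(C)C)C=C(C)C | intermediate
19 | lithium dienolate of 18 | C=CC(=C(OC)O[Li])[C@H](O[Si](C)(C)C(C)(C)C)[C@H](O[Si](C)(C)C(C)(C)C)C=C(C)C | intermediate (not isolated)
20 | (4S,5R)-4,5-bis(tert-butyldimethylsilyloxy)-3-[(tert-butyldimethylsilyloxy)(methoxy)methylidene]-7-methylocta-1,6-diene (ketene acetal geometry not defined) | C=CC(=C(OC)O[Si](C)(C)C(C)(C)C)[C@H](O[Si](C)(C)C(C)(C)C)[C@H](O[Si](C)(C)C(C)(C)C)C=C(C)C | intermediate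
21 | methyl (2E,5R,6E,10Z)-12-(benzoyloxy)-2-[(1S,2R)-1,2-bis(tert-butyldimethylsilyloxy)-4-methylpent-3-en-1-yl]-6,10-dimethyl-5-(trichlorosilyloxy)dodeca-2,6,10-trienoate | COC(=O)/C(=C/C[C@@H](O[Si](Cl)(Cl)Cl)/C(C)=C/CC/C(C)=C\COC(=O)c1ccccc1)[C@H](O[Si](C)(C)C(C)(C)C)[C@H](O[Si](C)(C)C(C)(C)C)C=C(C)C | intermediate (not isolated)
22 | methyl (2E,5R,6E,10Z)-12-(benzoyloxy)-2-[(1S,2R)-1,2-bis(tert-butyldimethylsilyloxy)-4-methylpent-3-en-1-yl]-5-hydroxy-6,10-dimethyldodeca-2,6,10-trienoate | COC(=O)/C(=C/C[C@@H](O)/C(C)=C/CC/C(C)=C\COC(=O)c1ccccc1)[C@H](O[Si](C)(C)C(C)(C)C)[C@H](O[Si](C)(C)C(C)(C)C)C=C(C)C | intermediate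
23 | methyl (2E,5R,6E,10Z)-12-(benzoyloxy)-2-[(1S,2R)-1,2-dihydroxy-4-methylpent-3-en-1-yl]-5-hydroxy-6,10-dimethyldodeca-2,6,10-trienoate | COC(=O)/C(=C/C[C@@H](O)/C(C)=C/CC/C(C)=C\COC(=O)c1ccccc1)[C@H](O)[C@H](O)C=C(C)C | intermediate (not isolated)
24 | (2Z,6E,8R)-8-hydroxy-10-[(3E,4S,5R)-4-hydroxy-5-(2-methylprop-1-en-1-yl)-2-oxooxolan-3-ylidene]-3,7-dimethyldeca-2,6-dien-1-yl benzoate | O[C@H](C/C=C1/C(=O)O[C@H](C=C(C)C)[C@H]1O)/C(C)=C/CC/C(C)=C\COC(=O)c1ccccc1 | intermediate
25 | (2Z,6E,8R)-8-acetoxy-10-[(3E,4S,5R)-4-acetoxy-5-(2-methylprop-1-en-1-yl)-2-oxooxolan-3-ylidene]-3,7-dimethyldeca-2,6-dien-1-yl benzoate | CC(=O)O[C@H](C/C=C1/C(=O)O[C@H](C=C(C)C)[C@H]1OC(C)=O)/C(C)=C/CC/C(C)=C\COC(=O)c1ccccc1 | target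

## Step count and least certain steps

Total step count: 15 (steps 1–3 for the enal, steps 4–12 for the dienolate, steps 13–15 for union and endgame). Longest linear sequence: 12 steps, from 6 to 25 (steps 4–15).

**Step 13 (key step).**
- Most likely problem: the branched, doubly silyloxylated α-substituent slows attack of the dienolate. A slow catalysed reaction lets uncatalysed or α-selective pathways compete and erodes facial selectivity at the aldehyde; the distant C12 and C13 centres might also work against the catalyst.
- Fallback: it sets out from 20 and 5 and comes back at 22. A vinylogous Mukaiyama aldol without chiral control (BF3·OEt2, CH2Cl2, −78 °C) is γ-selective for silyl dienolates and would give 22 together with its C8 epimer, methyl (2E,5S,6E,10Z)-12-(benzoyloxy)-2-[(1S,2R)-1,2-bis(tert-butyldimethylsilyloxy)-4-methylpent-3-en-1-yl]-5-hydroxy-6,10-dimethyldodeca-2,6,10-trienoate F1. The two are diastereomers and are separated by chromatography. F1 is inverted by a Mitsunobu reaction (ClCH2CO2H, PPh3, DIAD, toluene, 0 °C) to the (5R)-chloroacetate, methyl (2E,5R,6E,10Z)-12-(benzoyloxy)-2-[(1S,2R)-1,2-bis(tert-butyldimethylsilyloxy)-4-methylpent-3-en-1-yl]-5-(chloroacetoxy)-6,10-dimethyldodeca-2,6,10-trienoate F2. Thiourea and NaHCO3 in EtOH then remove the chloroacetyl group without touching the benzoate or the methyl ester and return 22.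

**Step 12.**
- Most likely problem: the lithium dienolate has a silyloxy leaving group β to the enolate carbon, so elimination of silanolate (E1cB) can compete with O-silylation while the mixture warms. γ-Deprotonation of the (E)-ethylidene ester may also be incomplete.
- Fallback: it sets out from 17 and comes back at 20, so step 11 is not needed. Two equivalents of LDA in THF–DMPU at −78 °C would give the dilithium alkoxide dienolate of 17 F3 (not isolated), a Fráter–Seebach-type dianion whose C12 oxygen is an oxide and cannot leave. An excess of TBSCl (−78 °C → rt) then silylates both oxygens to give 20.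

**Step 10.**
- Most likely problem: oxidative addition and transmetalation of the electron-poor α-bromo enoate may be slow, so that reductive loss of bromine or homocoupling prevails, and Felkin–Anh control at C12 may be only moderate.
- Fallback: it sets out from 14 and comes back at 20. Methyl crotonate is deprotonated with LDA (THF–DMPU, −78 °C) to the lithium dienolate of methyl crotonate F4 (not isolated), which adds to 14 through its α-carbon. This gives methyl (3S,4R)-4-(tert-butyldimethylsilyloxy)-2-ethenyl-3-hydroxy-6-methylhept-5-enoate F5 as a mixture at C2, with C3 set by the same Felkin–Anh preference; a minor C3 epimer is removed here. TBSOTf and 2,6-lutidine give methyl (3S,4R)-3,4-bis(tert-butyldimethylsilyloxy)-2-ethenyl-6-methylhept-5-enoate F6, and α-deprotonation with O-silylation under the conditions of step 12 erases C2 and gives 20.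

**Step 6.**
- Most likely problem: the acid may ionise the allylic C–O bond next to the trisubstituted alkene (a dimethylallyl-type cation), which would cause loss of configuration or 1,3-transposition of the diol.
- Fallback: it sets out from 6 and comes back at 12, and removes the acetal before the allylic system exists. The steps are:
  - Etherification (NaH, 4-methoxybenzyl chloride, DMF) gives (4R)-4-[(4-methoxybenzyloxy)methyl]-2,2-dimethyl-1,3-dioxolane F7.
  - AcOH/H2O gives (2S)-3-(4-methoxybenzyloxy)propane-1,2-diol F8.
  - TBSCl and imidazole give 1-{[(2R)-2,3-bis(tert-butyldimethylsilyloxy)propoxy]methyl}-4-methoxybenzene F9.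
  - DDQ in wet CH2Cl2 gives (2R)-2,3-bis(tert-butyldimethylsilyloxy)propan-1-ol F10.
  - Dess–Martin oxidation gives (2S)-2,3-bis(tert-butyldimethylsilyloxy)propanal F11.
  - Wittig reaction with ylide 9 gives 12.

## Further compounds

F1 | step 13 | methyl (2E,5S,6E,10Z)-12-(benzoyloxy)-2-[(1S,2R)-1,2-bis(tert-butyldimethylsilyloxy)-4-methylpent-3-en-1-yl]-5-hydroxy-6,10-dimethyldodeca-2,6,10-trienoate | COC(=O)/C(=C/C[C@H](O)/C(C)=C/CC/C(C)=C\COC(=O)c1ccccc1)[C@H](O[Si](C)(C)C(C)(C)C)[C@H](O[Si](C)(C)C(C)(C)C)C=C(C)C
F2 | step 13 | methyl (2E,5R,6E,10Z)-12-(benzoyloxy)-2-[(1S,2R)-1,2-bis(tert-butyldimethylsilyloxy)-4-methylpent-3-en-1-yl]-5-(chloroacetoxy)-6,10-dimethyldodeca-2,6,10-trienoate | COC(=O)/C(=C/C[C@@H](OC(=O)CCl)/C(C)=C/CC/C(C)=C\COC(=O)c1ccccc1)[C@H](O[Si](C)(C)C(C)(C)C)[C@H](O[Si](C)(C)C(C)(C)C)C=C(C)C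
F3 | step 12 | dilithium alkoxide dienolate of 17 (not isolated) | C=CC(=C(OC)O[Li])[C@H](O[Li])[C@H](O[Si](C)(C)C(C)(C)C)C=C(C)C
F4 | step 10 | lithium dienolate of methyl crotonate (not isolated) | C=CC=C(OC)O[Li]
F5 | step 10 | methyl (3S,4R)-4-(tert-butyldimethylsilyloxy)-2-ethenyl-3-hydroxy-6-methylhept-5-enoate (both C2 epimers) | COC(=O)C(C=C)[C@H](O)[C@H](O[Si](C)(C)C(C)(C)C)C=C(C)C
F6 | step 10 | methyl (3S,4R)-3,4-bis(tert-butyldimethylsilyloxy)-2-ethenyl-6-methylhept-5-enoate (both C2 epimers) | COC(=O)C(C=C)[C@H](O[Si](C)(C)C(C)(C)C)[C@H](O[Si](C)(C)C(C)(C)C)C=C(C)C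
F7 | step 6 | (4R)-4-[(4-methoxybenzyloxy)methyl]-2,2-dimethyl-1,3-dioxolane | COc1ccc(COC[C@@H]2COC(C)(C)O2)cc1
F8 | step 6 | (2S)-3-(4-methoxybenzyloxy)propane-1,2-diol | COc1ccc(COC[C@@H](O)CO)cc1
F9 | step 6 | 1-{[(2R)-2,3-bis(tert-butyldimethylsilyloxy)propoxy]methyl}-4-methoxybenzene | COc1ccc(COC[C@@H](O[Si](C)(C)C(C)(C)C)CO[Si](C)(C)C(C)(C)C)cc1
F10 | step 6 | (2R)-2,3-bis(tert-butyldimethylsilyloxy)propan-1-ol | OC[C@@H](O[Si](C)(C)C(C)(C)C)CO[Si](C)(C)C(C)(C)C
F11 | step 6 | (2S)-2,3-bis(tert-butyldimethylsilyloxy)propanal | O=C[C@@H](O[Si](C)(C)C(C)(C)C)CO[Si](C)(C)C(C)(C)C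
A1 | alternative 1 | (E)-alkylidene hydroxy lactone with free C12 hydroxyl and silyl ethers at C1 and C8 | CC(C)(C)[Si](C)(C)O[C@H](C/C=C1/C(=O)O[C@H](C=C(C)C)[C@H]1O)/C(C)=C/CC/C(C)=C\CO[Si](C)(C)C(C)(C)C
A2 | alternative 1 | alkynyl diol with C10≡C11 triple bond, free C12 and C13 hydroxyls, silyl ethers at C1 and C8 | CC(C)=C[C@@H](O)[C@@H](O)C#CC[C@@H](O[Si](C)(C)C(C)(C)C)/C(C)=C/CC/C(C)=C\CO[Si](C)(C)C(C)(C)C
A3 | alternative 2 | tris-silyl ether of the triol lactone | CC(C)(C)[Si](C)(C)O[C@H](C/C=C1/C(=O)O[C@H](C=C(C)C)[C@H]1O[Si](C)(C)C(C)(C)C)/C(C)=C/CC/C(C)=C\CO[Si](C)(C)C(C)(C)C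
A4 | alternative 2 | 1,3-dioxoisoindolin-2-yl (3R,4E,8Z)-3,10-bis(tert-butyldimethylsilyloxy)-4,8-dimethyldeca-4,8-dienoate | O=C(C[C@@H](O[Si](C)(C)C(C)(C)C)/C(C)=C/CC/C(C)=C\CO[Si](C)(C)C(C)(C)C)ON1C(=O)c2ccccc2C1=O
A5 | alternative 2 | (3E,4S,5R)-4-(tert-butyldimethylsilyloxy)-3-(iodomethylidene)-5-(2-methylprop-1-en-1-yl)oxolan-2-one | I/C=C1/C(=O)O[C@H](C=C(C)C)[C@H]1O[Si](C)(C)C(C)(C)C
A6 | alternative 2 | 2-deoxy-D-ribono-1,4-lactone, (4S,5R)-4-hydroxy-5-(hydroxymethyl)oxolan-2-one | O=C1C[C@H](O)[C@@H](CO)O1
A7 | alternative 3 | anti β-hydroxy-γ-(triethylsilyloxy) (E)-2-alkylidene ester | COC(=O)/C(=C/C[C@@H](O[Si](C)(C)C(C)(C)C)/C(C)=C/CC/C(C)=C\COC(=O)c1ccccc1)[C@H](O)[C@H](O[Si](CC)(CC)CC)C=C(C)C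
A8 | alternative 3 | methyl (2Z,5R,6E,10Z)-12-(benzoyloxy)-5-(tert-butyldimethylsilyloxy)-2-iodo-6,10-dimethyldodeca-2,6,10-trienoate | COC(=O)/C(I)=C/C[C@@H](O[Si](C)(C)C(C)(C)C)/C(C)=C/CC/C(C)=C\COC(=O)c1ccccc1
A9 | alternative 3 | (2R)-4-methyl-2-(triethylsilyloxy)pent-3-enal | CC(C)=C[C@@H](O[Si](CC)(CC)CC)C=O
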